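**Retrosynthetic overview**
1. Structural feature: the quaternary carbon C9b belongs to both the dihydrofuran ring (O5, C4a, C9b, C9a, C5a) and the cyclohexanone ring (C1–C4, C4a, C9b). Its two aliphatic ring bonds end at C4a and C1, both β to the C3 ketone, so C9b is the one-carbon donor and C4a=C4–C3(=O)–C2=C1 the double acceptor of a [5+1] double Michael annulation.
2. Donor and acceptor are joined through O5. The precursor is an arylacetate whose ortho oxygen carries the dienone as a β-aryloxy enone, with the vinyl ketone half stored as a β-chloroethyl ketone; it comes from an iodophenol ester and a terminal ynone by oxa-Michael addition.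
3. Ring order: dihydrofuran (C9b–C4a), then cyclohexanone (C9b–C1) in the same flask, and the 20-membered bis-lactam last.
4. Macrocycle disconnections: the N8–C(O) amide (macrolactamisation); the C8–C(sp) bond (Sonogashira coupling with a propiolamide that already carries the triamine, then syn semi-hydrogenation); and the Z alkene on C9b (Still–Gennari olefination of the C9b aldehyde made from the ester).
5. The triamine is assembled from putrescine and acrylonitrile, so N1, N4 and N8 are distinct from the outset (N8 trifluoroacetyl, N4 Boc, N1 acylated).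

Key step: step 6

Assumption: the sense of induction in step 6 cannot be predicted, so the cinchonidinium salt is written and its cinchoninium pseudo-enantiomer is taken instead if the antipode of 11 should prevail; dibenzofuran numbering (C1–C4, C4a, O5, C5a, C6–C9, C9a, C9b) and spermidine numbering (N1 propyl end, N4, N8 butyl end) are used for all compounds.

**Route**

Step 1
Reactants: 1 2-hydroxyphenylacetic acid
Product: 2 methyl 2-(2-hydroxyphenyl)acetate
Conditions: MeOH, H2SO4 (cat.), reflux
Reagents that add atoms: methanol, CO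
Why: Fischer esterification in a large excess of methanol favours the open methyl ester over the benzofuranone lactone.

Step 2
Reactants: 2 methyl 2-(2-hydroxyphenyl)acetate
Product: 3 methyl 2-(2-hydroxy-5-iodophenyl)acetate
Conditions: NIS (1.0 equiv), p-TsOH (10 mol %), MeCN, 0 °C → rt
Reagents that add atoms: N-iodosuccinimide, O=C1CCC(=O)N1I
Why: Electrophilic aromatic iodination is directed by the phenol to its free para position (future C8), and iodine is the halogen of choice because the later Sonogashira coupling with an electron-poor alkyne can then run at room temperature.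

Step 3
Reactants: 4 3-chloropropionyl chloride; 5 bis(trimethylsilyl)acetylene
Product: 6 5-chloro-1-(trimethylsilyl)pent-1-yn-3-one
Conditions: AlCl3 (1.1 equiv), CH2Cl2, 0 °C; ice/HCl quench
Reagents that add atoms: none
Why: Friedel–Crafts-type acyl-desilylation of the bis-silyl alkyne stops after one acylation because the ynone formed is deactivated.

Step 4
Reactants: 6 5-chloro-1-(trimethylsilyl)pent-1-yn-3-one
Product: 7 5-chloropent-1-yn-3-one
Conditions: aq. Na2B4O7 (0.01 M, cat.), MeOH, 0 °C, short contact; pH 5 quench; used at once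
Reagents that add atoms: none
Why: Base-catalysed protodesilylation of the carbonyl-activated alkynylsilane is fast enough in a weakly basic borate buffer that the β-chloro ketone should keep its HCl.

Step 5
Reactants: 3 methyl 2-(2-hydroxy-5-iodophenyl)acetate; 7 5-chloropent-1-yn-3-one
Product: 8 methyl 2-{2-[(E)-5-chloro-3-oxopent-1-enyloxy]-5-iodophenyl}acetate
Conditions: DABCO (5 mol %), CH2Cl2, 0 °C
Reagents that add atoms: none
Why: Amine-catalysed oxa-Michael addition of the phenol to the terminal ynone runs through a β-ammonium enone and should give the E β-aryloxy enone, while the small base load and low temperature spare the β-chloro ketone.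

Step 6
Reactants: 8 methyl 2-{2-[(E)-5-chloro-3-oxopent-1-enyloxy]-5-iodophenyl}acetate
Product: 11 methyl (4aR,9bS)-8-iodo-3-oxo-1,2,3,4,4a,9b-hexahydrodibenzofuran-9b-carboxylate, via cross-conjugated dienone 9 (not isolated), via stereolabile monoadduct 10 (not isolated)
Conditions: N-[4-(trifluoromethyl)benzyl]cinchonidinium bromide (10 mol %), powdered KOH (3 equiv), toluene (0.02 M), −20 °C, Ar
Reagents that add atoms: none
Why: Proposed new method: hydroxide carried into toluene by the chiral cation strips HCl from 8 (E1cB) to give dienone 9 and then deprotonates the arylacetate CH2, whose enolate closes 5-exo-trig on the aryloxy-bearing enone carbon (C9b–C4a, dihydrofuran ring) to give 10; renewed deprotonation at C9b and 6-endo-trig addition to the unsubstituted vinyl terminus (C9b–C1, cyclohexanone ring) give 11. The closest known reaction types are the [5+1] double Michael annulation of divinyl ketones with active methylene compounds and the phase-transfer Michael addition of α-aryl carbonyl enolates to vinyl ketones that creates quaternary carbons; untested are the O5 tether, the deactivated β-aryloxy acceptor and an arylacetate as donor. HCl is consumed by the achiral, insoluble base so that the chiral salt stays catalytic, and hydroxide is needed because the donor, although acidified by the meta iodine and the ortho vinylogous acyloxy group, is far less acidic than a malonate. In 10 both stereocentres are labile (C9b by enolisation, C4a by retro-Michael cleavage or by loss and re-addition of phenoxide), whereas the second closure makes C9b quaternary and should not revert at −20 °C, so the mixture drains through the fastest closure. Relative configuration is set by ring strain, since the C9b enolate can reach C1 only on the face that carries the C4a side chain (cis fusion), and absolute configuration by the catalyst, since in that enolate C4a is the only stereocentre and the cation (ion pair to the enolate, 9-OH hydrogen bond to the enone) decides which C4a antipode closes faster. The step needs the carbanion to attack the less electrophilic β-aryloxy carbon before any vinyl ketone, which the substrate secures by offering a five-membered transition state there against a nine-membered one at C1, while the 0.02 M dilution holds back intermolecular addition.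

Step 7
Reactants: 11 methyl (4aR,9bS)-8-iodo-3-oxo-1,2,3,4,4a,9b-hexahydrodibenzofuran-9b-carboxylate
Product: 12 methyl (4aR,9bS)-3,3-ethylenedioxy-8-iodo-1,2,3,4,4a,9b-hexahydrodibenzofuran-9b-carboxylate
Conditions: HOCH2CH2OH, p-TsOH (cat.), toluene, reflux, Dean–Stark
Reagents that add atoms: ethylene glycol, OCCO
Why: Acid-catalysed ketalisation with azeotropic water removal masks the only ketone, and any acid-induced opening of the β-aryloxy ketone can only re-close cis, so C4a stays tied to the fixed C9b.

Step 8
Reactants: 12 methyl (4aR,9bS)-3,3-ethylenedioxy-8-iodo-1,2,3,4,4a,9b-hexahydrodibenzofuran-9b-carboxylate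
Product: 13 [(4aR,9bR)-3,3-ethylenedioxy-8-iodo-1,2,3,4,4a,9b-hexahydrodibenzofuran-9b-yl]methanol
Conditions: DIBAL-H (2.5 equiv), CH2Cl2, −78 → 0 °C; Rochelle salt
Reagents that add atoms: none
Why: Hydride reduction of the neopentyl methyl ester with DIBAL-H leaves ketal, aryl iodide and aryl ether untouched (the descriptor at C9b changes only through CIP priorities).

Step 9
Reactants: 13 [(4aR,9bR)-3,3-ethylenedioxy-8-iodo-1,2,3,4,4a,9b-hexahydrodibenzofuran-9b-yl]methanol
Product: 14 (4aR,9bS)-3,3-ethylenedioxy-8-iodo-1,2,3,4,4a,9b-hexahydrodibenzofuran-9b-carbaldehyde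
Conditions: Dess–Martin periodinane, pyridine, CH2Cl2, 0 °C → rt
Reagents that add atoms: none
Why: Dess–Martin oxidation stops at the aldehyde, which has no α-hydrogen and therefore cannot epimerise.

Step 10
Reactants: 14 (4aR,9bS)-3,3-ethylenedioxy-8-iodo-1,2,3,4,4a,9b-hexahydrodibenzofuran-9b-carbaldehyde; 15 methyl bis(2,2,2-trifluoroethyl)phosphonoacetate
Product: 16 methyl (Z)-3-[(4aR,9bS)-3,3-ethylenedioxy-8-iodo-1,2,3,4,4a,9b-hexahydrodibenzofuran-9b-yl]acrylate
Conditions: KHMDS, 18-crown-6, THF, −78 °C
Reagents that add atoms: none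
Why: In the Still–Gennari olefination the adduct of the electron-poor phosphonate collapses fast and irreversibly, which should give the Z enoate under kinetic control, and the non-enolisable aldehyde tolerates the potassium base.

Step 11
Reactants: 17 1,4-diaminobutane (putrescine)
Product: 18 N-(4-aminobutyl)-2,2,2-trifluoroacetamide
Conditions: CF3CO2Et (1 equiv), 17 (5 equiv), MeOH, 0 °C
Reagents that add atoms: ethyl trifluoroacetate, CCOC(=O)C(F)(F)F
Why: Aminolysis of the activated ester by a fivefold excess of the diamine should give mainly the mono-trifluoroacetamide, which marks the future N8.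

Step 12
Reactants: 18 N-(4-aminobutyl)-2,2,2-trifluoroacetamide; 19 acrylonitrile
Product: 21 tert-butyl (2-cyanoethyl)[4-(trifluoroacetamido)butyl]carbamate, via cyanoethyl amine 20 (not isolated)
Conditions: 19 (1.05 equiv), EtOH, rt; then Boc2O, rt
Reagents that add atoms: di-tert-butyl dicarbonate, CC(C)(C)OC(=O)OC(=O)OC(C)(C)C
Why: Aza-Michael cyanoethylation of the primary amine followed by carbamate formation in the same flask installs the three-carbon arm and blocks N4.

Step 13
Reactants: 21 tert-butyl (2-cyanoethyl)[4-(trifluoroacetamido)butyl]carbamate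
Product: 22 tert-butyl (3-aminopropyl)[4-(trifluoroacetamido)butyl]carbamate
Conditions: H2 (4 atm), PtO2, AcOH, rt; aq. NaHCO3 work-up
Reagents that add atoms: none
Why: Catalytic hydrogenation of the nitrile in acidic medium traps the new primary amine (N1) as its salt, which suppresses secondary-amine formation and trifluoroacetyl migration.

Step 14
Reactants: 22 tert-butyl (3-aminopropyl)[4-(trifluoroacetamido)butyl]carbamate; 23 propiolic acid
Product: 25 tert-butyl [3-(propioloylamino)propyl][4-(trifluoroacetamido)butyl]carbamate, via O-acylisourea 24 (not isolated)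
Conditions: DCC, CH2Cl2, −10 → 0 °C (23 activated first, 22 added last)
Reagents that add atoms: none
Why: Carbodiimide amide coupling with the acid activated first at low temperature favours N-acylation over conjugate addition of the amine to the alkyne.

Step 15
Reactants: 16 methyl (Z)-3-[(4aR,9bS)-3,3-ethylenedioxy-8-iodo-1,2,3,4,4a,9b-hexahydrodibenzofuran-9b-yl]acrylate; 25 tert-butyl [3-(propioloylamino)propyl][4-(trifluoroacetamido)butyl]carbamate
Product: 26 the C8 alkynamide, i.e. 16 with iodine replaced by C≡C–C(O)NH(CH2)3N(Boc)(CH2)4NHCOCF3 (4aR,9bS; Z enoate)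
Conditions: PdCl2(PPh3)2 (5 mol %), CuI (10 mol %), Et3N, THF, rt, degassed
Reagents that add atoms: none
Why: Sonogashira coupling of the aryl iodide with the terminal propiolamide at room temperature attaches the C8 arm and the whole differentiated triamine at once, with N1 placed correctly on the cinnamoyl side.

Step 16
Reactants: 26 the C8 alkynamide
Product: 27 the Z,Z diene, i.e. 26 with the alkyne reduced to a (Z)-cinnamamide (4aR,9bS)
Conditions: H2 (1 atm), Lindlar catalyst, quinoline, EtOAc, rt, stopped after 1 equiv H2, light excluded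
Reagents that add atoms: none
Why: Lindlar semi-hydrogenation delivers hydrogen syn to the alkyne and should give the Z cinnamamide, the hindered disubstituted enoate being much slower to reduce.

Step 17
Reactants: 27 the Z,Z diene
Product: 29 the Z,Z amino acid with free N8H2 and free C9b-acrylic acid (N4 Boc and ketal kept; 4aR,9bS), via amino ester 28 (not isolated)
Conditions: LiOH, THF–MeOH–H2O, rt → 40 °C; 1 M HCl to pH 7
Reagents that add atoms: lithium hydroxide, [Li+].[OH-]
Why: Alkaline hydrolysis cleaves the trifluoroacetamide first and then saponifies the methyl ester, while Boc, ketal, the cinnamamide and both Z alkenes are inert to aqueous hydroxide at this temperature.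

Step 18
Reactants: 29 the Z,Z amino acid
Product: 31 the 20-membered Z,Z bis-lactam with N4 Boc and the C3 ethylene ketal (4aR,9bS), via pentafluorophenyl ester 30 (not isolated)
Conditions: FDPP, i-Pr2NEt, DMF (1 mM, slow addition), rt
Reagents that add atoms: none
Why: Macrolactamisation through an active ester at high dilution has only N8 as a free nucleophile, and the two cis alkenes turn both chain ends towards each other.

Step 19
Reactants: 31 the protected Z,Z bis-lactam
Product: 32 the target CNP0415009.2 (4aR,9bS; both alkenes Z)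
Conditions: TFA–CH2Cl2–H2O, 0 °C → rt, light excluded; aq. NaHCO3
Reagents that add atoms: water, O
Why: Acidolysis of the Boc carbamate and hydrolysis of the ketal occur in one operation under conditions too mild for acid-induced Z to E isomerisation, and reversible opening of the freed β-aryloxy ketone can only restore the cis fusion dictated by C9b.

**Compound list**
1 | 2-hydroxyphenylacetic acid | OC(=O)Cc1ccccc1O | starting material
2 | methyl 2-(2-hydroxyphenyl)acetate | COC(=O)Cc1ccccc1O | intermediate
3 | methyl 2-(2-hydroxy-5-iodophenyl)acetate | COC(=O)Cc1cc(I)ccc1O | intermediate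
4 | 3-chloropropionyl chloride | ClCCC(=O)Cl | starting material
5 | bis(trimethylsilyl)acetylene | C[Si](C)(C)C#C[Si](C)(C)C | starting material
6 | 5-chloro-1-(trimethylsilyl)pent-1-yn-3-one | C[Si](C)(C)C#CC(=O)CCCl | intermediate
7 | 5-chloropent-1-yn-3-one | C#CC(=O)CCCl | intermediate
8 | methyl 2-{2-[(E)-5-chloro-3-oxopent-1-enyloxy]-5-iodophenyl}acetate | COC(=O)Cc1cc(I)ccc1O/C=C/C(=O)CCCl | intermediate
9 | methyl 2-{5-iodo-2-[(E)-3-oxopenta-1,4-dienyloxy]phenyl}acetate (not isolated) | COC(=O)Cc1cc(I)ccc1O/C=C/C(=O)C=C | intermediate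
10 | methyl 5-iodo-2-(2-oxobut-3-enyl)-2,3-dihydrobenzofuran-3-carboxylate, equilibrating stereoisomers (not isolated) | COC(=O)C1c2cc(I)ccc2OC1CC(=O)C=C | intermediate
11 | methyl (4aR,9bS)-8-iodo-3-oxo-1,2,3,4,4a,9b-hexahydrodibenzofuran-9b-carboxylate | O=C1CC[C@]2(C(=O)OC)c3cc(I)ccc3O[C@@H]2C1 | intermediate
12 | methyl (4aR,9bS)-3,3-ethylenedioxy-8-iodo-1,2,3,4,4a,9b-hexahydrodibenzofuran-9b-carboxylate | C1COC2(O1)CC[C@]3(C(=O)OC)c4cc(I)ccc4O[C@@H]3C2 | intermediate
13 | [(4aR,9bR)-3,3-ethylenedioxy-8-iodo-1,2,3,4,4a,9b-hexahydrodibenzofuran-9b-yl]methanol | C1COC2(O1)CC[C@]3(CO)c4cc(I)ccc4O[C@@H]3C2 | intermediate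
14 | (4aR,9bS)-3,3-ethylenedioxy-8-iodo-1,2,3,4,4a,9b-hexahydrodibenzofuran-9b-carbaldehyde | C1COC2(O1)CC[C@]3(C=O)c4cc(I)ccc4O[C@@H]3C2 | intermediate
15 | methyl bis(2,2,2-trifluoroethyl)phosphonoacetate | COC(=O)CP(=O)(OCC(F)(F)F)OCC(F)(F)F | starting material
16 | methyl (Z)-3-[(4aR,9bS)-3,3-ethylenedioxy-8-iodo-1,2,3,4,4a,9b-hexahydrodibenzofuran-9b-yl]acrylate | C1COC2(O1)CC[C@]3(/C=C\C(=O)OC)c4cc(I)ccc4O[C@@H]3C2 | intermediate
17 | 1,4-diaminobutane (putrescine) | NCCCCN | starting material
18 | N-(4-aminobutyl)-2,2,2-trifluoroacetamide | NCCCCNC(=O)C(F)(F)F | intermediate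
19 | acrylonitrile | C=CC#N | starting material
20 | N-{4-[(2-cyanoethyl)amino]butyl}-2,2,2-trifluoroacetamide (not isolated) | N#CCCNCCCCNC(=O)C(F)(F)F | intermediate
21 | tert-butyl (2-cyanoethyl)[4-(trifluoroacetamido)butyl]carbamate | N#CCCN(C(=O)OC(C)(C)C)CCCCNC(=O)C(F)(F)F | intermediate
22 | tert-butyl (3-aminopropyl)[4-(trifluoroacetamido)butyl]carbamate | NCCCN(C(=O)OC(C)(C)C)CCCCNC(=O)C(F)(F)F | intermediate
23 | propiolic acid | C#CC(=O)O | starting material
24 | O-propioloyl-N,N'-dicyclohexylisourea (not isolated) | C#CC(=O)OC(=NC1CCCCC1)NC1CCCCC1 | intermediate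
25 | tert-butyl [3-(propioloylamino)propyl][4-(trifluoroacetamido)butyl]carbamate | C#CC(=O)NCCCN(C(=O)OC(C)(C)C)CCCCNC(=O)C(F)(F)F | intermediate
26 | methyl (Z)-3-[(4aR,9bS)-3,3-ethylenedioxy-8-{3-oxo-3-[(3-{Boc[4-(trifluoroacetamido)butyl]amino}propyl)amino]prop-1-ynyl}-1,2,3,4,4a,9b-hexahydrodibenzofuran-9b-yl]acrylate | C1COC2(O1)CC[C@]3(/C=C\C(=O)OC)c4cc(C#CC(=O)NCCCN(C(=O)OC(C)(C)C)CCCCNC(=O)C(F)(F)F)ccc4O[C@@H]3C2 | intermediate
27 | the (Z)-cinnamamide from 26 (4aR,9bS; both alkenes Z; methyl ester, N4 Boc, N8 trifluoroacetyl, ketal) | C1COC2(O1)CC[C@]3(/C=C\C(=O)OC)c4cc(/C=C\C(=O)NCCCN(C(=O)OC(C)(C)C)CCCCNC(=O)C(F)(F)F)ccc4O[C@@H]3C2 | intermediate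
28 | amino ester: 27 without the trifluoroacetyl group (not isolated) | C1COC2(O1)CC[C@]3(/C=C\C(=O)OC)c4cc(/C=C\C(=O)NCCCN(C(=O)OC(C)(C)C)CCCCN)ccc4O[C@@H]3C2 | intermediate
29 | amino acid: free N8H2 and free (Z)-acrylic acid on C9b (4aR,9bS; N4 Boc, ketal) | C1COC2(O1)CC[C@]3(/C=C\C(=O)O)c4cc(/C=C\C(=O)NCCCN(C(=O)OC(C)(C)C)CCCCN)ccc4O[C@@H]3C2 | intermediate
30 | pentafluorophenyl ester of 29 (not isolated) | C1COC2(O1)CC[C@]3(/C=C\C(=O)Oc5c(F)c(F)c(F)c(F)c5F)c4cc(/C=C\C(=O)NCCCN(C(=O)OC(C)(C)C)CCCCN)ccc4O[C@@H]3C2 | intermediate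
31 | 20-membered Z,Z bis-lactam, N4 Boc, C3 ethylene ketal (4aR,9bS) | C1COC2(O1)CC[C@]34/C=C\C(=O)NCCCCN(C(=O)OC(C)(C)C)CCCNC(=O)/C=C\c5ccc(c3c5)O[C@@H]4C2 | intermediate
32 | CNP0415009.2, (4aR,9bS), both alkenes Z | O=C1CC[C@]23/C=C\C(=O)NCCCCNCCCNC(=O)/C=C\c4ccc(c2c4)O[C@@H]3C1 | target

**Step count**
- Total: 19 steps.
- Longest linear sequence: 13 steps (1, 2, 5–10, 15–19).

**Steps most likely to fail**

Step 6.
- Intermolecular conjugate addition to the liberated vinyl ketone may outrun ring closure.
- Hydroxide may add to the vinylogous ester and cleave the aryl vinyl ether.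
- Loss of phenoxide from the monoadduct may be followed by lactonisation onto the methyl ester.
- The closure may take place on the KOH surface without the chiral cation, which would erode enantioselectivity.

The fallback sets out from 3 and returns at 11. It makes the two C9b bonds by separate, known reactions and sets C9b by desymmetrisation. Phenol 3 is protected (MOMCl, i-Pr2NEt) as the methoxymethyl ether F1. A t-BuOK-mediated double Michael addition to methyl acrylate gives the triester F2, which undergoes Dieckmann condensation in the same flask to the β-keto ester F3. Krapcho demethoxycarbonylation (LiCl, wet DMSO, heat) leaves the prochiral 4-aryl-4-carbomethoxycyclohexanone F4. Enantiotopic deprotonation with a chiral lithium amide (lithium bis[(R)-1-phenylethyl]amide or its antipode, TMSCl internal quench, THF, −100 °C) gives the silyl enol ether F5. IBX·4-methoxypyridine N-oxide oxidises it to the cyclohexenone F6. HCl in methanol then removes the acetal to free the phenol enone F7, which closes by intramolecular oxa-Michael addition, necessarily cis, to 11.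

Step 18. Acylation at the cis-acryloyl carbon next to the quaternary centre may be slow. The active ester then has time to oligomerise or to drift from Z to E through reversible conjugate addition of pentafluorophenoxide.

The fallback sets out from 16 and returns at 31. The congested amide is made bimolecularly and the ring is closed at the unhindered cinnamoyl end.
- The mirror-image triamine is made along the lines of steps 11–13. 1,3-Diaminopropane and ethyl trifluoroacetate give N-(3-aminopropyl)trifluoroacetamide F8. Alkylation with 4-bromobutyronitrile (i-Pr2NEt, MeCN) gives the cyanopropyl amine F9, Boc2O in the same flask gives the carbamate nitrile F10, and hydrogenation (PtO2, AcOH) gives the N8-free amine F11.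
- Saponification of 16 (LiOH) gives the Z acrylic acid F12, which is coupled with F11 (EDC, HOAt) to the iodo amide F13.
- Sonogashira coupling with methyl propiolate (PdCl2(PPh3)2, CuI, K2CO3, THF) gives the aryl propiolate F14. Lindlar semi-hydrogenation gives the Z cinnamate F15, and LiOH gives the amino acid F16.
- Its pentafluorophenyl ester F17, formed with FDPP at high dilution, closes on N1 to give 31.

Step 10. Addition to the neopentyl aldehyde may be sluggish and force higher temperatures. At those temperatures adduct formation becomes reversible and Z selectivity erodes.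

The fallback sets out from 14 and returns at 27. The Z geometry is taken from syn hydrogenation of an alkyne instead of from an olefination. The Ohira–Bestmann reagent (K2CO3, MeOH) converts 14 into the terminal alkyne F18. Silver-catalysed carboxylation (AgI, Cs2CO3, CO2, DMF) gives the alkynoic acid F19 as its caesium salt, which methyl iodide esterifies in the same flask to the methyl alkynoate F20. Sonogashira coupling with 25 as in step 15 gives the diyne F21, and Lindlar hydrogenation with two equivalents of hydrogen reduces both alkynes to give 27.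

**Further compounds**
F1 | step 6 | methyl 2-[5-iodo-2-(methoxymethoxy)phenyl]acetate | COCOc1ccc(I)cc1CC(=O)OC
F2 | step 6 | trimethyl 3-[5-iodo-2-(methoxymethoxy)phenyl]pentane-1,3,5-tricarboxylate | COC(=O)CCC(CCC(=O)OC)(C(=O)OC)c1cc(I)ccc1OCOC
F3 | step 6 | dimethyl 1-[5-iodo-2-(methoxymethoxy)phenyl]-4-oxocyclohexane-1,3-dicarboxylate | COC(=O)C1CC(C(=O)OC)(c2cc(I)ccc2OCOC)CCC1=O
F4 | step 6 | methyl 1-[5-iodo-2-(methoxymethoxy)phenyl]-4-oxocyclohexane-1-carboxylate | COC(=O)C1(c2cc(I)ccc2OCOC)CCC(=O)CC1
F5 | step 6 | methyl (R)-1-[5-iodo-2-(methoxymethoxy)phenyl]-4-(trimethylsilyloxy)cyclohex-3-ene-1-carboxylate | C[Si](C)(C)OC1=CC[C@@](C(=O)OC)(c2cc(I)ccc2OCOC)CC1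
F6 | step 6 | methyl (R)-1-[5-iodo-2-(methoxymethoxy)phenyl]-4-oxocyclohex-2-ene-1-carboxylate | O=C1CC[C@](C(=O)OC)(c2cc(I)ccc2OCOC)C=C1
F7 | step 6 | methyl (R)-1-(2-hydroxy-5-iodophenyl)-4-oxocyclohex-2-ene-1-carboxylate | O=C1CC[C@](C(=O)OC)(c2cc(I)ccc2O)C=C1
F8 | step 18 | N-(3-aminopropyl)-2,2,2-trifluoroacetamide | NCCCNC(=O)C(F)(F)F
F9 | step 18 | N-{3-[(3-cyanopropyl)amino]propyl}-2,2,2-trifluoroacetamide | N#CCCCNCCCNC(=O)C(F)(F)F
F10 | step 18 | tert-butyl (3-cyanopropyl)[3-(trifluoroacetamido)propyl]carbamate | N#CCCCN(C(=O)OC(C)(C)C)CCCNC(=O)C(F)(F)F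
F11 | step 18 | tert-butyl (4-aminobutyl)[3-(trifluoroacetamido)propyl]carbamate | NCCCCN(C(=O)OC(C)(C)C)CCCNC(=O)C(F)(F)F
F12 | step 18 | (Z)-3-[(4aR,9bS)-3,3-ethylenedioxy-8-iodo-1,2,3,4,4a,9b-hexahydrodibenzofuran-9b-yl]acrylic acid | C1COC2(O1)CC[C@]3(/C=C\C(=O)O)c4cc(I)ccc4O[C@@H]3C2
F13 | step 18 | N8 amide of F12 with F11 (aryl iodide kept) | C1COC2(O1)CC[C@]3(/C=C\C(=O)NCCCCN(C(=O)OC(C)(C)C)CCCNC(=O)C(F)(F)F)c4cc(I)ccc4O[C@@H]3C2
F14 | step 18 | F13 with iodine replaced by C≡C–CO2Me | C1COC2(O1)CC[C@]3(/C=C\C(=O)NCCCCN(C(=O)OC(C)(C)C)CCCNC(=O)C(F)(F)F)c4cc(C#CC(=O)OC)ccc4O[C@@H]3C2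
F15 | step 18 | methyl (Z)-cinnamate from F14 | C1COC2(O1)CC[C@]3(/C=C\C(=O)NCCCCN(C(=O)OC(C)(C)C)CCCNC(=O)C(F)(F)F)c4cc(/C=C\C(=O)OC)ccc4O[C@@H]3C2
F16 | step 18 | amino acid with free N1H2 and free (Z)-cinnamic acid | C1COC2(O1)CC[C@]3(/C=C\C(=O)NCCCCN(C(=O)OC(C)(C)C)CCCN)c4cc(/C=C\C(=O)O)ccc4O[C@@H]3C2
F17 | step 18 | pentafluorophenyl ester of F16 | C1COC2(O1)CC[C@]3(/C=C\C(=O)NCCCCN(C(=O)OC(C)(C)C)CCCN)c4cc(/C=C\C(=O)Oc5c(F)c(F)c(F)c(F)c5F)ccc4O[C@@H]3C2
F18 | step 10 | (4aR,9bS)-3,3-ethylenedioxy-9b-ethynyl-8-iodo-1,2,3,4,4a,9b-hexahydrodibenzofuran | C1COC2(O1)CC[C@]3(C#C)c4cc(I)ccc4O[C@@H]3C2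
F19 | step 10 | 3-[(4aR,9bS)-3,3-ethylenedioxy-8-iodo-1,2,3,4,4a,9b-hexahydrodibenzofuran-9b-yl]propiolic acid | C1COC2(O1)CC[C@]3(C#CC(=O)O)c4cc(I)ccc4O[C@@H]3C2
F20 | step 10 | methyl ester of F19 | C1COC2(O1)CC[C@]3(C#CC(=O)OC)c4cc(I)ccc4O[C@@H]3C2
F21 | step 10 | diyne: F20 with iodine replaced by C≡C–C(O)NH(CH2)3N(Boc)(CH2)4NHCOCF3 | C1COC2(O1)CC[C@]3(C#CC(=O)OC)c4cc(C#CC(=O)NCCCN(C(=O)OC(C)(C)C)CCCCNC(=O)C(F)(F)F)ccc4O[C@@H]3C2
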